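I started with the easy comparison: the absolute amount of Z in two flasks at one temperature that differ in Q.

| flask | Q | E | D | temperature | remark | time |
|---|---|---|---|---|---|---|
| north | 0.14 M | 0.45 M (fed, over 4.0 min) | 5.5 mM | 75 °C | run made earlier; the fed solution adds 0.10 times the starting volume |  |
| south-west | 0.19 M | 0.45 M (fed, over 4.0 min) | 5.5 mM | 86 °C | run made earlier; the fed solution adds 0.10 times the starting volume |  |
| north-west | 0.20 M | 0.45 M (fed, over 4.0 min) | 5.5 mM | 75 °C | run made earlier; the fed solution adds 0.10 times the starting volume |  |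
| green | 0.25 M | 0.450 M (fed, over 4.0 min) | 5.5 mM | 80 °C | the fed solution adds 0.10 times the starting volume | 10 min |
| red | 0.15 M | 0.450 M | 5.5 mM | 80 °C | everything together at the start, the whole solution of E included, so that from the start the volume is larger by 0.10 times the starting volume | 2.5 min |

- north (time / min: Z / %, Q / %): 0.667: 0.7, 99.2; 2.00: 3.6, 94.8; 3.00: 9.3, 91.1; 5.00: 24.7, 75.2; 8.00: 46.4, 52.2
- south-west (time / min: Z / %, Q / %): 1.33: 3.4, 96.8; 3.00: 15.5, 84.3; 4.00: 28.3, 71.0; 6.00: 53.1, 46.1; 8.00: 75.3, 24.2
- north-west (time / min: Z / %, Q / %): 0.667: 0, 99.1; 2.00: 2.9, 96.7; 3.00: 6.5, 92.6; 5.00: 17.3, 82.2; 8.00: 32.5, 67.3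

(each reading ± 0.5 percentage points)

- amounts are per litre of the starting volume; all of the dose is in the solution fed

- the winner by amount of Z, in percent of the Q charged; "neither" if no more than 2 percentage points parts them (green / red / neither)
- how much Z is there at the end, in percent of the Q charged: green
- how much Z is there at the end, in percent of the Q charged: red

1. At 8.00 min, north held 0.0650 M of Z and north-west 0.0650 M, although they began with 0.14 M and 0.20 M of Q. So I took these runs as zero order in Q.

2. In north, Z rose slowly at first and then steadily, so I let its rate follow the E present, meaning E fed minus Z: dZ/dt = kE, pseudo-first-order in E.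

3. To get k, I replaced each curve by its mean: the slope of Z after the feed, divided by the mean E over that stretch. North gave 0.0253 min⁻¹ and south-west gave 0.0635 min⁻¹. Interpolating ln k to 80 °C gave 0.0384 min⁻¹. This is my constant k, the Z formed per minute per unit of E present.

4. Green's slope started at zero and steepened as E came in, so I let Z grow with the square of time during the feed. Taking E as fed, the end of the feed at 4.0 min gave a knee at Z = k·E·t/2 = 0.0346 M.

5. After the knee, I let green's E decay exponentially, which put Z at 0.120 M at 10 min, or 48.1% of its Q. My curve reached its level, the Q charge of 0.25 M, at 23.0 min, later than the stop.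

6. Red started at its full slope, and k gave Z = 0.0412 M at 2.5 min, or 27.5% of its Q. So I expected green to win by 21 percentage points.

7. The forecast, a little above my figures, gave 49% for green and 28% for red, with the rate “therefore zero order in Q”.

    E + X → Z + L (k = 26400 M⁻¹ s⁻¹, Ea = 32.0 kJ mol⁻¹)
    2 X → J (k = 1.00 × 10⁹ M⁻¹ s⁻¹, Ea = 11.0 kJ mol⁻¹)
    Q + L → X (k = 1.10 × 10⁵ M⁻¹ s⁻¹, Ea = 33.0 kJ mol⁻¹)
    D → 2 L (k = 0.00786 min⁻¹, Ea = 121 kJ mol⁻¹)
    E → G (k = 4.17 × 10⁻⁵ min⁻¹, Ea = 129 kJ mol⁻¹)
    (constants at 80 °C)

8. Green ended at 48.9% and red at 28.8%, so green won. At 10.0 min, green still held 72.8% of its E, and k times that amount gave a slope of 0.0126 M min⁻¹, with 51% of its Q left. For the neighbour flask, green with 1.8 M of E, k put Z level with the Q charge at 5.81 min, before the stop, and that flask stood at 99.8% of Z at 10.0 min.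

All runs were generated by integration with made-up constants; noise was put on by code.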